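The cyclopentane ring (C1–C5; C5 is the spiro carbon) is treated as the sum of cyclopentadiene (C1–C2–C3) and an (E)-crotonyl unit (C4–C5). An auxiliary-controlled Diels–Alder reaction forms C3–C4 and C1–C5 in one operation and fixes C1, C4 and the absolute configuration; its product is a norbornene that bears no resemblance to the target. Ozonolysis then cuts the alkene bridge: one bridge carbon becomes C1′ of the side chain, the other is excised. A cis-fused γ-lactone templates the quaternary spiro centre, an aldol condensation closes the six-membered ring, and a radical hydroalkylation of the C1 vinyl group delivers the keto side chain.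

Key step: step 2

Remark on numbering: target atoms are numbered as a spiro[4.5]decene. C1 = ring CH bearing the side chain, C2/C3 = ring CH2, C4 = CHMe, C5 = spiro carbon, C6 = allylic CH2, C7 = vinylic CH, C8 = C–CO2Me, C9 = CHOH, C10 = CH2; the side chain runs from C1′ (CHMe) to the isopropyl group.

Remark on materials: cyclopentadiene is taken as freshly cracked commercial dicyclopentadiene.

Step 1
Reactants: 1 (4S)-4-benzyl-1,3-oxazolidin-2-one; 2 (2E)-but-2-enoyl chloride
Product: 3 (4S)-4-benzyl-3-[(2E)-but-2-enoyl]-1,3-oxazolidin-2-one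
Conditions: n-BuLi, THF, −78 °C; then 2, −78 to 0 °C
Reagents that add atoms: none
Why: N-acylation of the lithiated oxazolidinone by the acid chloride (imide formation) should give the dienophile with the (E)-alkene untouched.

Step 2
Reactants: 3 (4S)-4-benzyl-3-[(2E)-but-2-enoyl]-1,3-oxazolidin-2-one; 4 cyclopenta-1,3-diene
Product: 5 (4S)-4-benzyl-3-{[(1R,2R,3S,4S)-3-methylbicyclo[2.2.1]hept-5-en-2-yl]carbonyl}-1,3-oxazolidin-2-one (2-endo-acyl, 3-exo-methyl)
Conditions: Et2AlCl (1.4 equiv), CH2Cl2, −100 to −78 °C
Reagents that add atoms: none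
Why: Et2AlCl should hold imide 3 as a two-point chelate with an s-cis enoyl unit, and cyclopentadiene should add in a concerted suprafacial [4π+2π] cycloaddition, so that the bonds C3–C4 and C1–C5 of the future cyclopentane form in one event. The closest known reaction is the oxazolidinone-auxiliary-controlled Diels–Alder reaction of N-crotonyl imides with cyclopentadiene. Both rings of the norbornene (the future cyclopentane C1–C5 and the cyclohexene that contains the temporary two-carbon bridge) are closed by this single cycloaddition across the diene termini. The (E)-alkene puts the methyl group trans to the acyl group, and the endo transition state puts the acyl group on the face of the alkene bridge, so the bridge carbon on C1 (the later C1′) ends up trans to the C4 methyl group. The benzyl group shields one face of the chelated dienophile, so the diene should add anti to it and set C1, C3, C4 and C5 in the absolute sense. The step needs endo and π-facial selectivity; chelation and the benzyl group of the auxiliary secure both.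

Step 3
Reactants: 5 Diels–Alder adduct
Product: 8 (3aS,5R,6S,6aR)-5-(hydroxymethyl)-6-methylhexahydro-1H-cyclopenta[c]furan-1-one, via ozonide 6 (not isolated), via dihydroxy imide 7 (not isolated)
Conditions: O3, CH2Cl2, −78 °C; then NaBH4, MeOH, −78 to 0 °C
Reagents that add atoms: ozone [O-][O+]=O
Why: Ozonolysis with reductive (NaBH4) work-up should cut the strained alkene bridge to two primary alcohols; the one on C1, cis and adjacent to the acyl group, should lactonise onto the imide (intramolecular acyl transfer), releasing the auxiliary and telling the two bridge carbons apart without touching a stereocentre.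

Step 4
Reactants: 8 hydroxymethyl lactone
Product: 9 (3aS,5R,6S,6aR)-6-methyl-1-oxohexahydro-1H-cyclopenta[c]furan-5-carboxylic acid
Conditions: TEMPO (0.2 equiv), PhI(OAc)2 (2.2 equiv), MeCN/H2O 1:1, rt
Reagents that add atoms: water O
Why: Nitroxyl-catalysed oxidation of the primary alcohol through the aldehyde hydrate should give the carboxylic acid and leave the lactone intact.

Step 5
Reactants: 9 lactone acid
Product: 10 (3aS,6S,6aR)-6-methylhexahydro-1H-cyclopenta[c]furan-1-one
Conditions: 9-mesityl-10-phenylacridinium tetrafluoroborate (5 mol%), PhSSPh (10 mol%), iPr2NEt (20 mol%), CF3CH2OH, 450 nm LEDs, rt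
Reagents that add atoms: none
Why: Photoredox hydrodecarboxylation (carboxylate oxidation, loss of CO2, hydrogen-atom transfer from thiophenol) should remove the superfluous bridge carbon and leave C3 as a CH2 group.

Step 6
Reactants: 10 lactone; 11 but-3-en-2-one
Product: 13 (3aS,6S,6aR)-6-methyl-6a-(3-oxobutyl)hexahydro-1H-cyclopenta[c]furan-1-one, via silyl ketene acetal 12 (not isolated)
Conditions: LiN(iPr)2, THF, −78 °C, then Me3SiCl; solvent change to CH2Cl2; 11, TiCl4, −78 °C; aq. NaHCO3
Reagents that add atoms: none
Why: Mukaiyama–Michael addition of the silyl ketene acetal to the enone should build the quaternary C5; the cis-fused bicycle can only take the electrophile on its convex face, which places the oxobutyl chain (C10 side) cis to the C4 methyl group and leaves the carbonyl carbon (later C6) cis to the C1 substituent.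

Step 7
Reactants: 13 keto lactone
Product: 14 4-[1,2-bis(hydroxymethyl)-5-methylcyclopentyl]butan-2-ol (CH2OH groups cis; methyl cis to the hydroxybutyl chain; both epimers at the carbinol carbon)
Conditions: LiAlH4, THF, 0 °C to rt
Reagents that add atoms: none
Why: Hydride reduction of the lactone and the ketone should give the triol, which frees the C1′ carbon from the lactone without a protecting group.

Step 8
Reactants: 14 triol
Product: 15 5-methyl-1-(3-oxobutyl)cyclopentane-1,2-dicarbaldehyde (formyl groups cis; methyl cis to the oxobutyl chain)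
Conditions: (COCl)2, DMSO, CH2Cl2, −78 °C; Et3N, −78 to −20 °C
Reagents that add atoms: none
Why: Swern oxidation should convert all three alcohols at low temperature; C1 has no strong thermodynamic bias to epimerise because its neighbour C5 is quaternary.

Step 9
Reactants: 15 keto dialdehyde
Product: 16 2-ethenyl-5-methyl-1-(3-oxobutyl)cyclopentane-1-carbaldehyde (formyl and ethenyl cis; methyl cis to the oxobutyl chain)
Conditions: Ph3PCH3Br, KN(SiMe3)2, THF, 0 °C; then 15 (1.0 equiv of ylide), −78 °C
Reagents that add atoms: methyltriphenylphosphonium bromide C[P+](c1ccccc1)(c1ccccc1)c1ccccc1.[Br-]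
Why: Wittig methylenation should pick the aldehyde on the tertiary C1 over the neopentyl aldehyde on quaternary C5 and over the methyl ketone, giving the C1 vinyl group.

Step 10
Reactants: 16 vinyl keto aldehyde
Product: 18 1-ethenyl-4-methylspiro[4.5]dec-6-en-8-one (ethenyl cis to C6, methyl cis to C10), via aldol 17 (not isolated)
Conditions: KOH, MeOH, rt to 50 °C
Reagents that add atoms: none
Why: Intramolecular aldol condensation of the methyl ketone onto the non-enolisable aldehyde should close the six-membered ring as a 4,4-disubstituted cyclohexenone; the enone position marks which arm of C5 becomes C6.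

Step 11
Reactants: 18 spiro enone
Product: 19 1-ethenyl-9-hydroxy-4-methylspiro[4.5]dec-6-en-8-one (9-OH cis to C1)
Conditions: KN(SiMe3)2, THF, −78 °C; then 3-phenyl-2-(phenylsulfonyl)oxaziridine; aq. NH4Cl
Reagents that add atoms: 3-phenyl-2-(phenylsulfonyl)oxaziridine O=S(=O)(N1OC1c1ccccc1)c1ccccc1
Why: Oxaziridine hydroxylation of the kinetic α′-enolate (no γ-hydrogen is present) should occur at C9 on the ring face remote from the C4 methyl group, which projects over the C10–C9 edge, so the hydroxyl should end up cis to C1.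

Step 12
Reactants: 19 hydroxy enone
Product: 20 9-(tert-butyldimethylsilyloxy)-1-ethenyl-4-methylspiro[4.5]dec-6-en-8-one
Conditions: TBSOTf, 2,6-lutidine, CH2Cl2, −78 to 0 °C
Reagents that add atoms: tert-butyldimethylsilyl triflate CC(C)(C)[Si](C)(C)OS(=O)(=O)C(F)(F)F
Why: Silyl ether formation should mask the hydroxyl for the radical, hydrosilylation and carbonylation steps.

Step 13
Reactants: 20 silyl ether; 21 4-methylpent-1-en-3-one
Product: 22 9-(tert-butyldimethylsilyloxy)-4-methyl-1-[(2R)-6-methyl-5-oxoheptan-2-yl]spiro[4.5]dec-6-en-8-one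
Conditions: Fe(acac)3 (0.3 equiv), PhSiH3, EtOH/ethylene glycol, 60 °C, 21 (3 equiv)
Reagents that add atoms: none
Why: Markovnikov hydrogen-atom transfer from an iron hydride to the vinyl group, then Giese addition of the secondary C1′ radical to the enone, should build the whole side chain; in the conformer with C1–H eclipsing the radical methyl group the acceptor should approach anti to quaternary C5, giving (R) at C1′ as at C20 of 17-substituted steroids, and the ring enone offers the radical no 5-exo pathway.

Step 14
Reactants: 22 keto enone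
Product: 24 9-(tert-butyldimethylsilyloxy)-4-methyl-1-[(2R)-6-methyl-5-oxoheptan-2-yl]spiro[4.5]dec-7-en-8-yl trifluoromethanesulfonate, via triethylsilyl enol ether 23 (not isolated)
Conditions: RhCl(PPh3)3 (2 mol%), Et3SiH, benzene, 50 °C; then CsF, PhNTf2, DME, rt
Reagents that add atoms: N-phenylbis(trifluoromethanesulfonimide) O=S(=O)(N(c1ccccc1)S(=O)(=O)C(F)(F)F)C(F)(F)F
Why: Rhodium-catalysed 1,4-hydrosilylation should reduce only the enone and give the C8=C7 silyl enol ether regiospecifically, and fluoride-mediated triflation should turn it into the enol triflate while the isolated side-chain ketone stays untouched.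

Step 15
Reactants: 24 enol triflate
Product: 25 methyl 9-(tert-butyldimethylsilyloxy)-4-methyl-1-[(2R)-6-methyl-5-oxoheptan-2-yl]spiro[4.5]dec-7-ene-8-carboxylate
Conditions: Pd(OAc)2, PPh3, CO (1 atm), MeOH, Et3N, DMF, 50 °C
Reagents that add atoms: carbon monoxide [C-]#[O+]; methanol CO
Why: Palladium-catalysed methoxycarbonylation of the enol triflate should install the conjugated methyl ester at C8 with the double bond fixed at C7–C8.

Step 16
Reactants: 25 silyl ether ester
Product: 26 methyl (1R,4S,5S,9S)-9-hydroxy-4-methyl-1-[(2R)-6-methyl-5-oxoheptan-2-yl]spiro[4.5]dec-7-ene-8-carboxylate (target)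
Conditions: HF·pyridine, THF, 0 °C to rt
Reagents that add atoms: none
Why: Fluoride desilylation should free the allylic alcohol without affecting the ester, the ketone or any stereocentre.

Compound list
1 | (4S)-4-benzyl-1,3-oxazolidin-2-one | O=C1N[C@@H](Cc2ccccc2)CO1 | starting material
2 | (2E)-but-2-enoyl chloride | C/C=C/C(Cl)=O | starting material
3 | (4S)-4-benzyl-3-[(2E)-but-2-enoyl]-1,3-oxazolidin-2-one | C/C=C/C(=O)N1[C@@H](Cc2ccccc2)COC1=O | intermediate
4 | cyclopenta-1,3-diene | C1=CCC=C1 | starting material
5 | (4S)-4-benzyl-3-{[(1R,2R,3S,4S)-3-methylbicyclo[2.2.1]hept-5-en-2-yl]carbonyl}-1,3-oxazolidin-2-one | C[C@H]1[C@H]2C[C@H](C=C2)[C@@H]1C(=O)N3[C@@H](Cc4ccccc4)COC3=O | intermediate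
6 | ozonide (1,2,4-trioxolane) of 5, mixture at the two new acetal carbons | C[C@H]1[C@H]2C[C@H](C3OOC2O3)[C@@H]1C(=O)N4[C@@H](Cc5ccccc5)COC4=O | intermediate
7 | dihydroxy imide: N-acyl oxazolidinone of 2,4-bis(hydroxymethyl)-5-methylcyclopentanecarboxylic acid (acyl and both CH2OH groups cis, methyl trans) | C[C@H]1[C@H](CO)C[C@H](CO)[C@@H]1C(=O)N2[C@@H](Cc3ccccc3)COC2=O | intermediate
8 | (3aS,5R,6S,6aR)-5-(hydroxymethyl)-6-methylhexahydro-1H-cyclopenta[c]furan-1-one | C[C@H]1[C@H](CO)C[C@@H]2COC(=O)[C@H]12 | intermediate
9 | (3aS,5R,6S,6aR)-6-methyl-1-oxohexahydro-1H-cyclopenta[c]furan-5-carboxylic acid | C[C@H]1[C@H](C(=O)O)C[C@@H]2COC(=O)[C@H]12 | intermediate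
10 | (3aS,6S,6aR)-6-methylhexahydro-1H-cyclopenta[c]furan-1-one | C[C@H]1CC[C@@H]2COC(=O)[C@H]12 | intermediate
11 | but-3-en-2-one | C=CC(C)=O | starting material
12 | trimethylsilyl ketene acetal of 10 | C[C@H]1CC[C@@H]2COC(O[Si](C)(C)C)=C12 | intermediate
13 | (3aS,6S,6aR)-6-methyl-6a-(3-oxobutyl)hexahydro-1H-cyclopenta[c]furan-1-one | C[C@H]1CC[C@@H]2COC(=O)[C@]12CCC(C)=O | intermediate
14 | 4-[1,2-bis(hydroxymethyl)-5-methylcyclopentyl]butan-2-ol (CH2OH groups cis, methyl cis to the hydroxybutyl chain, carbinol epimers) | OC[C@@]1(CCC(C)O)[C@@H](CO)CC[C@@H]1C | intermediate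
15 | 5-methyl-1-(3-oxobutyl)cyclopentane-1,2-dicarbaldehyde (formyl groups cis) | O=C[C@@]1(CCC(C)=O)[C@@H](C=O)CC[C@@H]1C | intermediate
16 | 2-ethenyl-5-methyl-1-(3-oxobutyl)cyclopentane-1-carbaldehyde (formyl and ethenyl cis) | O=C[C@@]1(CCC(C)=O)[C@@H](C=C)CC[C@@H]1C | intermediate
17 | 1-ethenyl-6-hydroxy-4-methylspiro[4.5]decan-8-one (aldol, carbinol epimers) | O=C1CC(O)[C@@]2(CC1)[C@@H](C=C)CC[C@@H]2C | intermediate
18 | 1-ethenyl-4-methylspiro[4.5]dec-6-en-8-one (ethenyl cis to C6, methyl cis to C10) | O=C1C=C[C@@]2(CC1)[C@@H](C=C)CC[C@@H]2C | intermediate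
19 | 1-ethenyl-9-hydroxy-4-methylspiro[4.5]dec-6-en-8-one (9-OH cis to C1) | O=C1C=C[C@@]2(C[C@@H]1O)[C@@H](C=C)CC[C@@H]2C | intermediate
20 | 9-(tert-butyldimethylsilyloxy)-1-ethenyl-4-methylspiro[4.5]dec-6-en-8-one | O=C1C=C[C@@]2(C[C@@H]1O[Si](C)(C)C(C)(C)C)[C@@H](C=C)CC[C@@H]2C | intermediate
21 | 4-methylpent-1-en-3-one | C=CC(=O)C(C)C | starting material
22 | 9-(tert-butyldimethylsilyloxy)-4-methyl-1-[(2R)-6-methyl-5-oxoheptan-2-yl]spiro[4.5]dec-6-en-8-one | O=C1C=C[C@@]2(C[C@@H]1O[Si](C)(C)C(C)(C)C)[C@@H]([C@H](C)CCC(=O)C(C)C)CC[C@@H]2C | intermediate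
23 | triethylsilyl enol ether of the 8-ketone (C7=C8) | CC[Si](CC)(CC)OC1=CC[C@@]2(C[C@@H]1O[Si](C)(C)C(C)(C)C)[C@@H]([C@H](C)CCC(=O)C(C)C)CC[C@@H]2C | intermediate
24 | 9-(tert-butyldimethylsilyloxy)-4-methyl-1-[(2R)-6-methyl-5-oxoheptan-2-yl]spiro[4.5]dec-7-en-8-yl trifluoromethanesulfonate | O=S(=O)(OC1=CC[C@@]2(C[C@@H]1O[Si](C)(C)C(C)(C)C)[C@@H]([C@H](C)CCC(=O)C(C)C)CC[C@@H]2C)C(F)(F)F | intermediate
25 | methyl 9-(tert-butyldimethylsilyloxy)-4-methyl-1-[(2R)-6-methyl-5-oxoheptan-2-yl]spiro[4.5]dec-7-ene-8-carboxylate | COC(=O)C1=CC[C@@]2(C[C@@H]1O[Si](C)(C)C(C)(C)C)[C@@H]([C@H](C)CCC(=O)C(C)C)CC[C@@H]2C | intermediate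
26 | methyl (1R,4S,5S,9S)-9-hydroxy-4-methyl-1-[(2R)-6-methyl-5-oxoheptan-2-yl]spiro[4.5]dec-7-ene-8-carboxylate | COC(=O)C1=CC[C@@]2(C[C@@H]1O)[C@@H]([C@H](C)CCC(=O)C(C)C)CC[C@@H]2C | target

Total step count: 16. Longest linear sequence: 16 steps (from 1 to 26).

Steps most likely to fail

Step 6. The tetrasubstituted silyl ketene acetal must bond at the ring-fusion carbon next to, and cis to, the methyl-bearing carbon; the addition may be slow enough for desilylation or polymerisation of the enone to take over. Fallback: setting out from 10, the lithium enolate (LiN(iPr)2, THF/HMPA, −78 °C) would be alkylated with the more reactive allylic halide 1,3-dichlorobut-2-ene, again on the convex face, to give the 6a-(3-chlorobut-2-enyl) lactone F1. Hydrolysis of the vinyl chloride in cold concentrated H2SO4 would then lead back to 13.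

Step 9. Chemoselectivity among two aldehydes and a ketone may be lost, and the basic ylide may epimerise the formyl-bearing C1. Fallback: setting out from 14, nitroxyl oxidation (TEMPO, PhI(OAc)2, 1 equiv) of the less hindered primary alcohol would give an aldehyde that is trapped by the neopentyl CH2OH as the five-membered lactol F2. Wittig methylenation of this lactol (Ph3P=CH2, excess) would give the vinyl diol F3, and Swern oxidation of both remaining alcohols would come back to 16.

Step 13. Facial selectivity at the new C1′ centre rests only on the conformational preference of a secondary radical, and the radical may be reduced to an ethyl group before it adds. Fallback: setting out from 20, rhodium-catalysed branched-selective asymmetric hydroformylation (Rh(acac)(CO)2, BOBPHOS ligand, CO/H2) would set C1′ under ligand control and give the branched aldehyde F4. Horner–Wadsworth–Emmons olefination with dimethyl (3-methyl-2-oxobutyl)phosphonate (LiCl, iPr2NEt, MeCN) would give the side-chain enone F5. Conjugate reduction of this unhindered enone with [(Ph3P)CuH]6, which should spare the hindered ring enone, would come back to 22.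

Further compounds
F1 | step 6 | (3aS,6S,6aR)-6a-(3-chlorobut-2-enyl)-6-methylhexahydro-1H-cyclopenta[c]furan-1-one | C[C@H]1CC[C@@H]2COC(=O)[C@]12CC=C(C)Cl
F2 | step 9 | lactol: 6a-(3-hydroxybutyl)-6-methylhexahydro-1H-cyclopenta[c]furan-3-ol (cis-fused, hemiacetal carbon on C1 of the target numbering) | C[C@H]1CC[C@@H]2C(O)OC[C@]12CCC(C)O
F3 | step 9 | 4-[2-ethenyl-1-(hydroxymethyl)-5-methylcyclopentyl]butan-2-ol (CH2OH and ethenyl cis) | OC[C@@]1(CCC(C)O)[C@@H](C=C)CC[C@@H]1C
F4 | step 13 | (2S)-2-[9-(tert-butyldimethylsilyloxy)-4-methyl-8-oxospiro[4.5]dec-6-en-1-yl]propanal | O=C1C=C[C@@]2(C[C@@H]1O[Si](C)(C)C(C)(C)C)[C@@H]([C@H](C)C=O)CC[C@@H]2C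
F5 | step 13 | 9-(tert-butyldimethylsilyloxy)-4-methyl-1-[(2R,3E)-6-methyl-5-oxohept-3-en-2-yl]spiro[4.5]dec-6-en-8-one | O=C1C=C[C@@]2(C[C@@H]1O[Si](C)(C)C(C)(C)C)[C@@H]([C@H](C)/C=C/C(=O)C(C)C)CC[C@@H]2C
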